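**Retrosynthetic overview**
- The target is a mono-acetate of a resorcinol whose two phenol oxygens are homotopic, so the last step is cleavage of one of two equivalent aryl acetates of a diacetate.
- The C2–O bond and the only stereocentre are disconnected together: enantioselective anti-Markovnikov addition of water across an (E)-1-aryl-tetradec-1-ene (key step, new).
- The (E)-alkene diacetate comes from tetradec-1-yne, pinacolborane and 5-bromoresorcinol in one flask (hydroboration, Suzuki–Miyaura coupling, acetylation).
- No ring is constructed; the benzene ring is bought.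

Assumption: the sense of induction of the new ion-pair catalyst in step 2 cannot be predicted, so the IDPi enantiomer that gives the (S)-alcohol is used (both antipodes are equally available).

**Step 1**
Reactants: 1 tetradec-1-yne; 2 pinacolborane; 3 5-bromobenzene-1,3-diol (5-bromoresorcinol)
Product: 6 5-[(E)-tetradec-1-en-1-yl]-1,3-phenylene diacetate, via alkenyl pinacolboronate 4 (not isolated), via alkenylresorcinol 5 (not isolated)
Conditions: 1 (1.15 equiv), 2 (1.2 equiv), Cp2Zr(H)Cl (5 mol%), Et3N (10 mol%), neat, 60 °C; then 3 (1.0 equiv), Pd(OAc)2/SPhos (2/4 mol%), K3PO4 (4 equiv), dioxane/H2O 10:1, 80 °C; then Ac2O (5 equiv), DMAP (5 mol%), 0 °C to rt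
Reagents that add atoms: acetic anhydride, CC(=O)OC(C)=O
Why: Zr-catalysed syn-hydroboration of the terminal alkyne gives only the (E)-alkenylboronate, Suzuki–Miyaura coupling proceeds with retention of alkene geometry on the bromoresorcinol as its phenoxide, and the phenoxides are O-acetylated in the same flask (Schotten–Baumann-type acylation); no stereocentre is formed.

**Step 2**
Reactants: 6 5-[(E)-tetradec-1-en-1-yl]-1,3-phenylene diacetate
Product: 7 5-[(2S)-2-hydroxytetradecyl]-1,3-phenylene diacetate
Conditions: [3,6-di-tert-butyl-9-mesityl-10-phenylacridinium][IDPi] pre-formed salt (5 mol%, no achiral counter-anion), (PhS)2 (10 mol%), H2O (5 equiv), CH2Cl2 (0.025 M), 450 nm LEDs, 0 °C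
Reagents that add atoms: water, O
Why: Proposed new method: the excited acridinium (E*red about +2.1 V) oxidises the β-alkylstyrene to its radical cation, which in CH2Cl2 stays in a contact ion pair with the confined chiral imidodiphosphorimidate (IDPi) anion; a water molecule hydrogen-bonded to the anion is delivered inside that pocket to one face of the β-carbon (C2), the position whose attack leaves the stabilised benzylic radical, so the C2–O bond and the (S) stereocentre are formed in the same enantio-determining step; the anion takes up the proton, the benzylic radical is reduced to CH2 by hydrogen-atom transfer from PhSH, and the thiyl radical reoxidises the acridine radical and is reprotonated by IDPi–H, closing both cycles; the closest known reaction types are the racemic acridinium/thiol photoredox anti-Markovnikov hydration of β-alkylstyrenes and asymmetric counteranion-directed photoredox catalysis of styrene radical cations with IDPi anions, shown so far for cycloadditions and not for capture by an oxygen nucleophile.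

**Step 3**
Reactants: 7 5-[(2S)-2-hydroxytetradecyl]-1,3-phenylene diacetate
Product: 8 3-hydroxy-5-[(2S)-2-hydroxytetradecyl]phenyl acetate
Conditions: LiOH·H2O (2.0 equiv), THF/H2O 4:1, 0 °C, about 1 h; then 1 M HCl to pH 4–5
Reagents that add atoms: none
Why: Saponification (acyl–oxygen cleavage) of one of two homotopic aryl acetates is self-limiting because each cleavage consumes two equivalents of hydroxide (acetate plus phenoxide) and the meta-phenoxide formed deactivates the remaining ester; the secondary alcohol and its stereocentre are not touched.

**Compound list**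
1 | tetradec-1-yne | CCCCCCCCCCCCC#C | starting material
2 | pinacolborane (4,4,5,5-tetramethyl-1,3,2-dioxaborolane) | CC1(C)OBOC1(C)C | starting material
3 | 5-bromobenzene-1,3-diol (5-bromoresorcinol) | Oc1cc(O)cc(Br)c1 | starting material
4 | 4,4,5,5-tetramethyl-2-[(E)-tetradec-1-en-1-yl]-1,3,2-dioxaborolane | CCCCCCCCCCCC/C=C/B1OC(C)(C)C(C)(C)O1 | intermediate
5 | 5-[(E)-tetradec-1-en-1-yl]benzene-1,3-diol (formed as its dipotassium phenoxide) | CCCCCCCCCCCC/C=C/c1cc(O)cc(O)c1 | intermediate
6 | 5-[(E)-tetradec-1-en-1-yl]-1,3-phenylene diacetate | CCCCCCCCCCCC/C=C/c1cc(OC(C)=O)cc(OC(C)=O)c1 | intermediate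
7 | 5-[(2S)-2-hydroxytetradecyl]-1,3-phenylene diacetate | CCCCCCCCCCCC[C@H](O)Cc1cc(OC(C)=O)cc(OC(C)=O)c1 | intermediate
8 | 3-hydroxy-5-[(2S)-2-hydroxytetradecyl]phenyl acetate | CCCCCCCCCCCC[C@H](O)Cc1cc(O)cc(OC(C)=O)c1 | target

**Step count and risks**
Total step count: 3. Longest linear sequence: 3.

Steps most likely to fail:

Step 2 (the proposed new step). The risks are insufficient enantiocontrol in the water-capture event, sluggish oxidation of the electron-poor diacetoxystyrene (about +2.0 V), and acid-promoted Markovnikov side reactions from IDPi–H. The fallback uses known chemistry, sets out from 6 and comes back at 7. Compound 6 is epoxidised with the L-fructose-derived (ent-)Shi ketone used in excess at pH 7.5–8 (Oxone, NaHCO3, MeCN/aqueous Na2EDTA, 0 °C), conditions mild enough for the aryl acetates. The D-fructose ketone gives the (R,R) series with trans-β-alkylstyrenes, so the ent-ketone gives 5-[(2S,3S)-3-dodecyloxiran-2-yl]-1,3-phenylene diacetate F3. Hydrogenolysis over Pd/C (H2 1 atm, EtOAc, rt) then cleaves only the benzylic C–O bond; the C2–O bond and its configuration are kept, giving 7.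

Step 1. The risks are slow oxidative addition into the electron-rich bromoresorcinol dianion and incomplete acetylation in the wet medium. The fallback sets out from 3 (with 1) and comes back at 6. Compound 3 is first acetylated (Ac2O, pyridine, DMAP cat., CH2Cl2) to 5-bromo-1,3-phenylene diacetate F1. Separately, 1 is hydrozirconated with stoichiometric Cp2Zr(H)Cl (THF, rt) to chlorobis(cyclopentadienyl)[(E)-tetradec-1-en-1-yl]zirconium F2. F2 is cross-coupled with F1 under Pd(PPh3)4 (5 mol%, THF, 50 °C) in a base-free Negishi-type coupling that leaves the aryl acetates intact and gives 6 directly.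

Step 3. The risks are over-hydrolysis to the triol or incomplete conversion, giving a mixture of di-, mono- and non-acetylated material. The fallback sets out from 7 and comes back at 8. Both aryl acetates are removed by methanolysis (K2CO3 cat., MeOH, rt) to 5-[(2S)-2-hydroxytetradecyl]benzene-1,3-diol F4. F4 is then mono-acetylated on phenoxide oxygen with Ac2O (1.0 equiv) in aqueous NaOH/THF at 0 °C, which is selective for phenoxide over the secondary alcohol. The mono-acetate 8 is separated, and recovered F4 and 7 are recycled.

**Further compounds**
F1 | step 1 | 5-bromo-1,3-phenylene diacetate | CC(=O)Oc1cc(Br)cc(OC(C)=O)c1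
F2 | step 1 | chlorobis(cyclopentadienyl)[(E)-tetradec-1-en-1-yl]zirconium | CCCCCCCCCCCC/C=C/[Zr](Cl)(C1C=CC=C1)C1C=CC=C1
F3 | step 2 | 5-[(2S,3S)-3-dodecyloxiran-2-yl]-1,3-phenylene diacetate | CCCCCCCCCCCC[C@@H]1O[C@H]1c1cc(OC(C)=O)cc(OC(C)=O)c1
F4 | step 3 | 5-[(2S)-2-hydroxytetradecyl]benzene-1,3-diol | CCCCCCCCCCCC[C@H](O)Cc1cc(O)cc(O)c1
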